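**Plan**

1. Locants (germacrane style, used for all ring intermediates): ring C1–C10 with C4 = CH(CH3), C6 = lactone carbinol carbon, C7 = ring-fusion CH carrying C11, C8 = acyloxy carbon, C9=C10 = ring-cis alkene, C14 = CH2OH on C10; C11/C12/C13 = lactone alpha-carbon, carbonyl and methylene.
2. Retrosynthesis: cut the C8 ester (Mitsunobu, inversion), then C11=C13 and the C12–O lactone bond, then the ring bond C3–C4 while a bond C1–C6 that the target does not contain is drawn in (retro anionic oxy-Cope), then C5–C6 (propenyl addition to a ketone), and last the cyclohexene into three acyclic pieces (C9–C8 aldehyde, C7–C6 nitroalkene, C14–C10–C1–C2–C3 enal).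
3. Enabling feature: C6 carries oxygen and lies two bonds from C4, and C9=C10 is ring-cis, so the six atoms C6, C7, C8, C9, C10, C1 can be held as a cyclohex-9-ene whose temporary C1–C6 bond joins an alkoxide/(E)-propenyl carbon to a vinyl-bearing carbon. The ten-membered ring is this six-membered ring plus the four-carbon bridge C5, C4, C3, C2, and the alkoxide oxygen ends as the lactone oxygen.
4. Forward order: cyclohexene from three components (two aminocatalytic Michael additions, aldol condensation), Nef reaction and propenyl addition, ring expansion to the cyclodecadienone (C3–C4 formed, C1–C6 cleaved), saturation of C1=C2, C6 reduction, lactone, methylene, ester.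
5. Stereochemistry: C7 (and C8 as its epimer) from the (S)-prolinol catalyst, temporary C1 from the (R)-catalyst, temporary C6 by addition anti to the C7/C1 chains. C6/C1 are relayed to C4 through the chair transition state; C6–O comes from a reduction directed by the C8 ether; C8 is inverted in the Mitsunobu esterification; the ring-cis alkene comes from the cyclohexene and the side-chain alkene from a syn-hydrostannation.

Key step: step 14

Assumption: the facial sense of both aminocatalytic steps is taken from the usual shielding model of diphenylprolinol silyl ethers (as for propanal with beta-nitrostyrene); TBS = tert-butyldimethylsilyl, TBDPS = tert-butyldiphenylsilyl, PMB = 4-methoxybenzyl.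

**Route**

Step 1
Reactants: 1 3-(TBS-oxy)propanal; 2 nitromethane
Product: 4 (E)-tert-butyldimethyl[(4-nitrobut-3-en-1-yl)oxy]silane, via nitro alcohol 3 (not isolated)
Conditions: MeNO2 (5 equiv), Et3N (cat.), CH2Cl2, 0 °C to rt; then MsCl, Et3N, 0 °C
Reagents that add atoms: none
Why: Henry (nitroaldol) addition followed by mesylation and E1cB elimination should give the conjugated (E)-nitroalkene.

Step 2
Reactants: 5 acrolein; 6 benzeneselenol
Product: 7 3-(phenylselanyl)propanal
Conditions: CH2Cl2, 0 °C to rt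
Reagents that add atoms: none
Why: Conjugate (selena-Michael) addition of the soft selenol to the enal should be fast and needs no catalyst; the selenide is a masked vinyl group.

Step 3
Reactants: 7 3-(phenylselanyl)propanal; 8 (triphenylphosphoranylidene)acetaldehyde
Product: 9 (E)-5-(phenylselanyl)pent-2-enal
Conditions: toluene, 80 °C
Reagents that add atoms: none
Why: Wittig olefination with the stabilised formyl ylide should give the (E)-enal.

Step 4
Reactants: 10 but-2-yne-1,4-diol
Product: 11 (E)-2-(tributylstannyl)but-2-ene-1,4-diol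
Conditions: Bu3SnH, PdCl2(PPh3)2 (2 mol%), THF, rt
Reagents that add atoms: tributylstannane, CCCC[SnH](CCCC)CCCC
Why: Palladium-catalysed hydrostannation is a syn addition, so H and Sn end cis and the two CH2OH groups end cis on the alkene; the alkyne is symmetrical, so there is no regiochemical issue.

Step 5
Reactants: 11 (E)-2-(tributylstannyl)but-2-ene-1,4-diol
Product: 12 tributyl(2,2-dimethyl-4,7-dihydro-1,3-dioxepin-5-yl)stannane
Conditions: 2,2-dimethoxypropane, pyridinium p-toluenesulfonate (cat.), CH2Cl2, rt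
Reagents that add atoms: 2,2-dimethoxypropane, COC(C)(C)OC
Why: Transacetalisation of the cis-disposed 1,4-diol should close the seven-membered isopropylidene acetal, which also locks the alkene geometry.

Step 6
Reactants: 12 tributyl(2,2-dimethyl-4,7-dihydro-1,3-dioxepin-5-yl)stannane
Product: 14 2,2-dimethyl-4,7-dihydro-1,3-dioxepine-5-carboxylic acid, via vinyllithium 13 (not isolated)
Conditions: n-BuLi, THF, −78 °C; then CO2; cold dilute HCl to pH 4
Reagents that add atoms: carbon dioxide, O=C=O
Why: Tin–lithium exchange with retention and carboxylation of the vinyllithium should give the acetonide-protected 4,5-dihydroxytiglic acid.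

Step 7
Reactants: 15 2-(PMB-oxy)acetaldehyde; 4 (E)-tert-butyldimethyl[(4-nitrobut-3-en-1-yl)oxy]silane
Product: 16 (2R,3S)-2-(PMB-oxy)-3-(nitromethyl)-5-(TBS-oxy)pentanal
Conditions: (S)-α,α-diphenylprolinol trimethylsilyl ether (10 mol%), ClCH2CO2H (20 mol%), CH2Cl2, 0 °C to rt
Reagents that add atoms: none
Why: Enamine-catalysed asymmetric Michael addition of an alkoxyacetaldehyde to a nitroalkene: the anti enamine is attacked on the face remote from the CPh2OSiMe3 group through a synclinal transition state, which should give the syn adduct and set C7 in its final configuration and C8 as the epimer of the target.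

Step 8
Reactants: 16 (2R,3S)-2-(PMB-oxy)-3-(nitromethyl)-5-(TBS-oxy)pentanal; 9 (E)-5-(phenylselanyl)pent-2-enal
Product: 19 7-[2-(TBS-oxy)ethyl]-8-(PMB-oxy)-6-nitro-1-[2-(phenylselanyl)ethyl]cyclohex-9-ene-10-carbaldehyde (C8 ether trans to the C7 chain; C1 chain cis to the C7 chain; C6 epimers), via nitro dialdehyde 17 (not isolated), via aldol 18 (not isolated)
Conditions: (R)-α,α-diphenylprolinol trimethylsilyl ether (20 mol%), PhCO2H (20 mol%), toluene, 0 °C to rt
Reagents that add atoms: none
Why: Iminium activation of 9 by the (R)-catalyst lets the nitronate carbon C6 add to C1 on the unshielded face (sets C1 cis to the C7 chain), and the resulting enamine closes the ring by aldol condensation on the C9 aldehyde (organocatalytic nitro-Michael/aldol annulation of the triple-cascade type), which fixes C9=C10 as a ring alkene.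

Step 9
Reactants: 19 the cyclohexenecarbaldehyde
Product: 20 the corresponding 10-(hydroxymethyl)cyclohex-9-ene (C14 alcohol)
Conditions: NaBH4, CeCl3·7H2O, MeOH, −40 °C
Reagents that add atoms: none
Why: Luche 1,2-reduction of the enal should leave the nitro group, the selenide and the ethers untouched.

Step 10
Reactants: 20 the C14 alcohol
Product: 21 its 14-O-TBDPS ether
Conditions: TBDPSCl, imidazole, CH2Cl2, rt
Reagents that add atoms: tert-butyl(chloro)diphenylsilane, CC(C)(C)[Si](Cl)(c1ccccc1)c1ccccc1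
Why: Silylation of the primary allylic alcohol gives the robust ether that is carried to the last step.

Step 11
Reactants: 21 the nitrocyclohexene
Product: 23 10-(TBDPS-oxymethyl)-8-(PMB-oxy)-7-[2-(TBS-oxy)ethyl]-1-[2-(phenylselanyl)ethyl]cyclohex-9-en-6-one (C7/C8 trans; C7/C1 cis), via sodium nitronate 22 (not isolated)
Conditions: NaOMe, MeOH, 0 °C; then TiCl3 (aq.), NH4OAc buffer (pH 5–6), THF, 0 °C to rt
Reagents that add atoms: water, O
Why: Nef reaction in its reductive variant (trivalent titanium reduces the nitronate to the imine, which is hydrolysed) should unveil the C6 ketone under buffered, non-basic conditions; C1, now alpha to the carbonyl, can only relax towards the desired all-equatorial isomer.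

Step 12
Reactants: 23 the cyclohex-9-en-6-one; 24 (E)-1-bromoprop-1-ene
Product: 25 6-[(E)-prop-1-enyl]-10-(TBDPS-oxymethyl)-8-(PMB-oxy)-7-[2-(TBS-oxy)ethyl]-1-[2-(phenylselanyl)ethyl]cyclohex-9-en-6-ol (C6–OH cis to the C7 and C1 chains; propenyl trans to them)
Conditions: 24, t-BuLi (2 equiv), Et2O, −78 °C; CeCl3 (anhydrous), THF, −78 °C; then 23, −78 °C; aq. NH4Cl
Reagents that add atoms: none
Why: 1,2-Addition of the weakly basic organocerium reagent to the enolisable beta,gamma-unsaturated ketone should occur anti to the two cis alpha-substituents at C7 and C1, setting C6 with the propenyl group trans to the future vinyl group.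

Step 13
Reactants: 25 the selenide carbinol
Product: 27 6-[(E)-prop-1-enyl]-1-vinyl-10-(TBDPS-oxymethyl)-8-(PMB-oxy)-7-[2-(TBS-oxy)ethyl]cyclohex-9-en-6-ol (propenyl and vinyl trans), via selenoxide 26 (not isolated)
Conditions: mCPBA (1.0 equiv), CH2Cl2, −78 °C; then i-Pr2NH, warm to 40 °C
Reagents that add atoms: none
Why: Selective oxidation at selenium and syn-elimination of the primary selenoxide should release the C1 vinyl group (C2=C3) without touching C1.

Step 14
Reactants: 27 the trans-1-vinyl-6-propenylcyclohex-9-en-6-ol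
Product: 30 (4R)-4-methyl-10-(TBDPS-oxymethyl)-8-(PMB-oxy)-7-[2-(TBS-oxy)ethyl]cyclodeca-1,9-dien-6-one (C1=C2 trans in the ring; C9=C10 ring-cis), via potassium alkoxide 28 (not isolated), via potassium enolate 29 (not isolated)
Conditions: KH, 18-crown-6, THF, 0 °C to rt (50 °C if slow); aq. NH4Cl at −78 °C
Reagents that add atoms: none
Why: Deprotonation gives the tertiary potassium alkoxide, whose C1–C6 bond is weakened so that a concerted [3,3] shift (anionic oxy-Cope rearrangement, as in the ring expansion of 1,2-divinylcyclohexanols to cyclodec-5-enones) forms C3–C4 while C1–C6 breaks and delivers the C5=C6 enolate, which is protonated on work-up. The ten-membered ring is closed by ring expansion: the six-membered ring (C6, C7, C8, C9, C10, C1) takes up the four carbons C5, C4, C3, C2 through a chair-like six-centre transition state trans-fused to the cyclohexene, with propenyl and vinyl trans-diequatorial. C4 is the only new stereocentre and is set by chirality transfer from C6 and C1 through this chair, in which the methyl group of the (E)-propenyl unit is pseudo-equatorial; C1=C2 emerges trans and the ring-cis C9=C10 alkene is carried over unchanged. The step needs periselectivity for the vinyl group over the ring alkene C9=C10 (which with C1–C6 and the propenyl group forms a second 1,5-diene) and must not fragment ionically; the vinyl group reaches a chair whereas the ring alkene could only react through a strained bridged boat, and enolate formation makes the shift irreversible. C7 and C8 are untouched because the enolate forms regiospecifically towards C5 and is quenched cold.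

Step 15
Reactants: 30 the cyclodeca-1,9-dien-6-one
Product: 31 (4R)-4-methyl-10-(TBDPS-oxymethyl)-8-(PMB-oxy)-7-[2-(TBS-oxy)ethyl]cyclodec-9-en-6-one
Conditions: dipotassium azodicarboxylate, AcOH, MeOH/CH2Cl2, 0 °C to rt
Reagents that add atoms: none
Why: Diimide reduction should saturate the strained trans-disubstituted C1=C2 alkene much faster than the hindered trisubstituted C9=C10 alkene, and it forms no hydrazone with the ketone.

Step 16
Reactants: 31 the cyclodec-9-en-6-one
Product: 32 the cyclodec-9-en-6-ol (C6–OH cis to C8–OPMB and trans to the C7 chain)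
Conditions: Zn(BH4)2, Et2O, −30 °C
Reagents that add atoms: none
Why: Chelation-controlled hydride reduction of a beta-alkoxy ketone: zinc bridges the C6 carbonyl and the C8 ether oxygen and external hydride delivery should give the 1,3-syn alcohol, which is the C6 configuration of the target.

Step 17
Reactants: 32 the C6 alcohol
Product: 33 the 6,12-diol (free primary C12–OH)
Conditions: camphorsulfonic acid (cat.), MeOH/CH2Cl2, 0 °C
Reagents that add atoms: none
Why: Acid-catalysed methanolysis should cleave the primary TBS ether selectively in the presence of the TBDPS and PMB ethers.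

Step 18
Reactants: 33 the 6,12-diol
Product: 35 the trans-fused 6,12-lactone (saturated at C11), via lactol 34 (not isolated)
Conditions: TEMPO (2,2,6,6-tetramethylpiperidin-1-oxyl, 20 mol%), PhI(OAc)2 (3 equiv), CH2Cl2, rt
Reagents that add atoms: none
Why: Oxidative lactonisation of a 1,4-diol: the primary alcohol is oxidised to the aldehyde, which closes to the lactol and is oxidised again, while the secondary C6–OH is not oxidised.

Step 19
Reactants: 35 the saturated lactone
Product: 38 the alpha-methylene lactone (C11=C13), via Mannich base 36 (not isolated), via ammonium iodide 37 (not isolated)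
Conditions: lithium diisopropylamide, THF, −78 °C; CH2=NMe2 I (Eschenmoser's salt), −78 °C to rt; then MeI, MeOH, rt; then NaHCO3 (aq.)/CH2Cl2, rt
Reagents that add atoms: N,N-dimethylmethyleneiminium iodide, C=[N+](C)C.[I-]
Why: Eschenmoser methylenation (Mannich reaction of the lactone enolate, quaternisation, Hofmann-type elimination) is the standard entry to alpha-methylene gamma-lactones and no other acidic site is present.

Step 20
Reactants: 38 the alpha-methylene lactone
Product: 39 the C8 alcohol (C8–OH on the same face as O6, epimeric to the target at C8)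
Conditions: DDQ, CH2Cl2/pH 7 buffer (10:1), 0 °C
Reagents that add atoms: none
Why: Oxidative cleavage of the PMB ether should leave the silyl ether, the alkenes and the lactone untouched.

Step 21
Reactants: 39 the C8 alcohol; 14 2,2-dimethyl-4,7-dihydro-1,3-dioxepine-5-carboxylic acid
Product: 40 the C8 ester of inverted configuration (protected target)
Conditions: PPh3, diisopropyl azodicarboxylate, toluene, 0 °C to rt
Reagents that add atoms: none
Why: Mitsunobu esterification: the carboxylate displaces the activated C8 oxygen by SN2, so the ester is formed with inversion and C8 reaches the configuration of the target.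

Step 22
Reactants: 40 the protected target
Product: 41 CNP0131216.2 (target)
Conditions: HF (48% aq.), MeCN, 0 °C to rt
Reagents that add atoms: none
Why: Aqueous HF should cleave the TBDPS ether and hydrolyse the isopropylidene acetal in one operation without harming the alpha-methylene lactone or the allylic ester.

**Compound list**

1 | 3-[(tert-butyldimethylsilyl)oxy]propanal | O=CCCO[Si](C)(C)C(C)(C)C | starting material
2 | nitromethane | C[N+](=O)[O-] | starting material
3 | 4-(TBS-oxy)-1-nitrobutan-2-ol (racemic) | [O-][N+](=O)CC(O)CCO[Si](C)(C)C(C)(C)C | intermediate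
4 | (E)-tert-butyldimethyl[(4-nitrobut-3-en-1-yl)oxy]silane | [O-][N+](=O)/C=C/CCO[Si](C)(C)C(C)(C)C | intermediate
5 | acrolein | C=CC=O | starting material
6 | benzeneselenol | [SeH]c1ccccc1 | starting material
7 | 3-(phenylselanyl)propanal | O=CCC[Se]c1ccccc1 | intermediate
8 | (triphenylphosphoranylidene)acetaldehyde | O=CC=P(c1ccccc1)(c1ccccc1)c1ccccc1 | starting material
9 | (E)-5-(phenylselanyl)pent-2-enal | O=C/C=C/CC[Se]c1ccccc1 | intermediate
10 | but-2-yne-1,4-diol | OCC#CCO | starting material
11 | (E)-2-(tributylstannyl)but-2-ene-1,4-diol | OC/C=C(\CO)[Sn](CCCC)(CCCC)CCCC | intermediate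
12 | tributyl(2,2-dimethyl-4,7-dihydro-1,3-dioxepin-5-yl)stannane | CC1(C)OCC=C(CO1)[Sn](CCCC)(CCCC)CCCC | intermediate
13 | (2,2-dimethyl-4,7-dihydro-1,3-dioxepin-5-yl)lithium | CC1(C)OCC=C([Li])CO1 | intermediate
14 | 2,2-dimethyl-4,7-dihydro-1,3-dioxepine-5-carboxylic acid | CC1(C)OCC=C(CO1)C(=O)O | intermediate
15 | 2-[(4-methoxybenzyl)oxy]acetaldehyde | O=CCOCc1ccc(OC)cc1 | starting material
16 | (2R,3S)-2-(PMB-oxy)-3-(nitromethyl)-5-(TBS-oxy)pentanal | O=C[C@H](OCc1ccc(OC)cc1)[C@@H](CCO[Si](C)(C)C(C)(C)C)C[N+](=O)[O-] | intermediate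
17 | acyclic nitro dialdehyde (C1–C6 bond formed; C6 epimers) | O=CC[C@H](CC[Se]c1ccccc1)C([N+](=O)[O-])[C@H](CCO[Si](C)(C)C(C)(C)C)[C@@H](OCc1ccc(OC)cc1)C=O | intermediate
18 | cyclised aldol (9-hydroxy-10-formylcyclohexane; C9/C10 unassigned) | O=CC1C(O)[C@H](OCc2ccc(OC)cc2)[C@@H](CCO[Si](C)(C)C(C)(C)C)C([N+](=O)[O-])[C@H]1CC[Se]c1ccccc1 | intermediate
19 | 7-[2-(TBS-oxy)ethyl]-8-(PMB-oxy)-6-nitro-1-[2-(phenylselanyl)ethyl]cyclohex-9-ene-10-carbaldehyde (C7/C8 trans; C7/C1 cis; C6 epimers) | O=CC1=C[C@H](OCc2ccc(OC)cc2)[C@@H](CCO[Si](C)(C)C(C)(C)C)C([N+](=O)[O-])[C@H]1CC[Se]c1ccccc1 | intermediate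
20 | the 10-(hydroxymethyl) analogue of 19 | OCC1=C[C@H](OCc2ccc(OC)cc2)[C@@H](CCO[Si](C)(C)C(C)(C)C)C([N+](=O)[O-])[C@H]1CC[Se]c1ccccc1 | intermediate
21 | the 14-O-TBDPS ether of 20 | CC(C)(C)[Si](c1ccccc1)(c1ccccc1)OCC1=C[C@H](OCc2ccc(OC)cc2)[C@@H](CCO[Si](C)(C)C(C)(C)C)C([N+](=O)[O-])[C@H]1CC[Se]c1ccccc1 | intermediate
22 | sodium nitronate of 21 | [Na+].[O-][N+]([O-])=C1[C@H](CCO[Si](C)(C)C(C)(C)C)[C@@H](OCc2ccc(OC)cc2)C=C(CO[Si](c2ccccc2)(c2ccccc2)C(C)(C)C)[C@@H]1CC[Se]c1ccccc1 | intermediate
23 | 10-(TBDPS-oxymethyl)-8-(PMB-oxy)-7-[2-(TBS-oxy)ethyl]-1-[2-(phenylselanyl)ethyl]cyclohex-9-en-6-one (C7/C8 trans; C7/C1 cis) | O=C1[C@H](CCO[Si](C)(C)C(C)(C)C)[C@@H](OCc2ccc(OC)cc2)C=C(CO[Si](c2ccccc2)(c2ccccc2)C(C)(C)C)[C@@H]1CC[Se]c1ccccc1 | intermediate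
24 | (E)-1-bromoprop-1-ene | C/C=C/Br | starting material
25 | 6-[(E)-prop-1-enyl]cyclohex-9-en-6-ol from 23 (OH cis to the C7 and C1 chains) | C/C=C/[C@@]1(O)[C@H](CCO[Si](C)(C)C(C)(C)C)[C@@H](OCc2ccc(OC)cc2)C=C(CO[Si](c2ccccc2)(c2ccccc2)C(C)(C)C)[C@@H]1CC[Se]c1ccccc1 | intermediate
26 | selenoxide of 25 | C/C=C/[C@@]1(O)[C@H](CCO[Si](C)(C)C(C)(C)C)[C@@H](OCc2ccc(OC)cc2)C=C(CO[Si](c2ccccc2)(c2ccccc2)C(C)(C)C)[C@@H]1CC[Se](=O)c1ccccc1 | intermediate
27 | 6-[(E)-prop-1-enyl]-1-vinylcyclohex-9-en-6-ol (propenyl/vinyl trans; OH cis to vinyl and to the C7 chain) | C/C=C/[C@@]1(O)[C@H](CCO[Si](C)(C)C(C)(C)C)[C@@H](OCc2ccc(OC)cc2)C=C(CO[Si](c2ccccc2)(c2ccccc2)C(C)(C)C)[C@@H]1C=C | intermediate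
28 | potassium alkoxide of 27 | [K+].C/C=C/[C@@]1([O-])[C@H](CCO[Si](C)(C)C(C)(C)C)[C@@H](OCc2ccc(OC)cc2)C=C(CO[Si](c2ccccc2)(c2ccccc2)C(C)(C)C)[C@@H]1C=C | intermediate
29 | potassium C5=C6 enolate of 30 (C4 and C7 trans on the enolate) | [K+].[O-]/C1=C\[C@H](C)C/C=C/C(CO[Si](c2ccccc2)(c2ccccc2)C(C)(C)C)=C\[C@H](OCc2ccc(OC)cc2)[C@H]1CCO[Si](C)(C)C(C)(C)C | intermediate
30 | (4R)-4-methyl-10-(TBDPS-oxymethyl)-8-(PMB-oxy)-7-[2-(TBS-oxy)ethyl]cyclodeca-1,9-dien-6-one (C1=C2 ring-trans; C9=C10 ring-cis) | O=C1C[C@H](C)C/C=C/C(CO[Si](c2ccccc2)(c2ccccc2)C(C)(C)C)=C\[C@H](OCc2ccc(OC)cc2)[C@H]1CCO[Si](C)(C)C(C)(C)C | intermediate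
31 | (4R)-4-methyl-10-(TBDPS-oxymethyl)-8-(PMB-oxy)-7-[2-(TBS-oxy)ethyl]cyclodec-9-en-6-one | O=C1C[C@H](C)CCC/C(CO[Si](c2ccccc2)(c2ccccc2)C(C)(C)C)=C\[C@H](OCc2ccc(OC)cc2)[C@H]1CCO[Si](C)(C)C(C)(C)C | intermediate
32 | cyclodec-9-en-6-ol from 31 (C6–OH cis to C8–OPMB; trans to the C7 chain) | O[C@@H]1C[C@H](C)CCC/C(CO[Si](c2ccccc2)(c2ccccc2)C(C)(C)C)=C\[C@H](OCc2ccc(OC)cc2)[C@H]1CCO[Si](C)(C)C(C)(C)C | intermediate
33 | 6,12-diol (TBS removed) | O[C@@H]1C[C@H](C)CCC/C(CO[Si](c2ccccc2)(c2ccccc2)C(C)(C)C)=C\[C@H](OCc2ccc(OC)cc2)[C@H]1CCO | intermediate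
34 | lactol (C12 hemiacetal on O6) | OC1O[C@@H]2C[C@H](C)CCC/C(CO[Si](c3ccccc3)(c3ccccc3)C(C)(C)C)=C\[C@H](OCc3ccc(OC)cc3)[C@H]2C1 | intermediate
35 | trans-fused 6,12-lactone with 8-OPMB and 14-OTBDPS | O=C1O[C@@H]2C[C@H](C)CCC/C(CO[Si](c3ccccc3)(c3ccccc3)C(C)(C)C)=C\[C@H](OCc3ccc(OC)cc3)[C@H]2C1 | intermediate
36 | 11-(dimethylaminomethyl) lactone (Mannich base; C11 unassigned) | CN(C)CC1C(=O)O[C@@H]2C[C@H](C)CCC/C(CO[Si](c3ccccc3)(c3ccccc3)C(C)(C)C)=C\[C@H](OCc3ccc(OC)cc3)[C@@H]12 | intermediate
37 | trimethylammonium iodide of 36 | C[N+](C)(C)CC1C(=O)O[C@@H]2C[C@H](C)CCC/C(CO[Si](c3ccccc3)(c3ccccc3)C(C)(C)C)=C\[C@H](OCc3ccc(OC)cc3)[C@@H]12.[I-] | intermediate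
38 | alpha-methylene lactone with 8-OPMB and 14-OTBDPS | C=C1C(=O)O[C@@H]2C[C@H](C)CCC/C(CO[Si](c3ccccc3)(c3ccccc3)C(C)(C)C)=C\[C@H](OCc3ccc(OC)cc3)[C@@H]12 | intermediate
39 | C8 alcohol (8-epi with respect to the target; 14-OTBDPS) | C=C1C(=O)O[C@@H]2C[C@H](C)CCC/C(CO[Si](c3ccccc3)(c3ccccc3)C(C)(C)C)=C\[C@H](O)[C@@H]12 | intermediate
40 | C8 ester with the acetonide acid (C8 inverted; 14-OTBDPS) | C=C1C(=O)O[C@@H]2C[C@H](C)CCC/C(CO[Si](c3ccccc3)(c3ccccc3)C(C)(C)C)=C\[C@@H](OC(=O)C3=CCOC(C)(C)OC3)[C@@H]12 | intermediate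
41 | CNP0131216.2 | C=C1C(=O)O[C@@H]2C[C@H](C)CCC/C(CO)=C\[C@@H](OC(=O)/C(=C/CO)CO)[C@@H]12 | target

**Summary and risks**

Total step count: 22. Longest linear sequence: 17 steps (steps 1 and 7–22, from 1 to 41).

Steps most likely to fail:

Step 14. The alkoxide may cleave the C1–C6 bond ionically to an enone and a pentadienyl anion that recombine at the ring-alkene terminus (net 1,3 shift). The doubly allylic C1–H may be removed, or the product enolate may equilibrate and expel the C8 ether. The fallback avoids all anionic species. It sets out from 27: N-(trimethylsilyl)imidazole caps the tertiary alcohol to give the trimethylsilyl ether F1. This is heated in o-dichlorobenzene at 200–220 °C in base-washed glass, so that a neutral siloxy-Cope rearrangement through the same chair gives the trimethylsilyl enol ether F2. K2CO3 in methanol then releases the ketone, and the route is rejoined at 30.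

Step 16. Hydride may be delivered to the other face of the C6 carbonyl, because the conformation of the ten-membered ring and not the zinc chelate may decide. The fallback uses the wrong epimer productively and sets out from 31. The C6-epimeric alcohol F3 is desilylated with camphorsulfonic acid in methanol to the diol F4 and oxidised with TEMPO/PhI(OAc)2 to the cis-fused lactone F5. LiOH opens it to the hydroxy acid F6, and an intramolecular Mitsunobu lactonisation (PPh3, diisopropyl azodicarboxylate) closes the ring with inversion at C6. The route is rejoined at 35.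

Step 21. SN2 displacement at the hindered allylic C8 may be outrun by elimination towards the C9=C10 alkene, by allylic transposition, or by acyl transfer with retention. The fallback replaces substitution by an oxidation–reduction sequence and sets out from 39. Dess–Martin periodinane gives the C8 ketone F7. Luche reduction (NaBH4, CeCl3·7H2O, MeOH, −78 °C) should add hydride anti to the C7–C11 bond and give the 8-epimeric alcohol F8 with the configuration of the target. F8 is acylated with 14 under Yamaguchi conditions (2,4,6-trichlorobenzoyl chloride, Et3N, 4-(dimethylamino)pyridine) with retention. The route is rejoined at 40.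

Further compounds
F1 | step 14 | trimethylsilyl ether of 27 | C/C=C/[C@@]1(O[Si](C)(C)C)[C@H](CCO[Si](C)(C)C(C)(C)C)[C@@H](OCc2ccc(OC)cc2)C=C(CO[Si](c2ccccc2)(c2ccccc2)C(C)(C)C)[C@@H]1C=C
F2 | step 14 | trimethylsilyl enol ether (C5=C6) of 30 | C[Si](C)(C)O/C1=C\[C@H](C)C/C=C/C(CO[Si](c2ccccc2)(c2ccccc2)C(C)(C)C)=C\[C@H](OCc2ccc(OC)cc2)[C@H]1CCO[Si](C)(C)C(C)(C)C
F3 | step 16 | C6 epimer of 32 | O[C@H]1C[C@H](C)CCC/C(CO[Si](c2ccccc2)(c2ccccc2)C(C)(C)C)=C\[C@H](OCc2ccc(OC)cc2)[C@H]1CCO[Si](C)(C)C(C)(C)C
F4 | step 16 | C6 epimer of 33 | O[C@H]1C[C@H](C)CCC/C(CO[Si](c2ccccc2)(c2ccccc2)C(C)(C)C)=C\[C@H](OCc2ccc(OC)cc2)[C@H]1CCO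
F5 | step 16 | cis-fused 6,12-lactone (C6 epimer of 35) | O=C1O[C@H]2C[C@H](C)CCC/C(CO[Si](c3ccccc3)(c3ccccc3)C(C)(C)C)=C\[C@H](OCc3ccc(OC)cc3)[C@H]2C1
F6 | step 16 | 6-hydroxy-12-carboxylic acid from F5 | O[C@H]1C[C@H](C)CCC/C(CO[Si](c2ccccc2)(c2ccccc2)C(C)(C)C)=C\[C@H](OCc2ccc(OC)cc2)[C@H]1CC(=O)O
F7 | step 21 | C8 ketone (enone) from 39 | C=C1C(=O)O[C@@H]2C[C@H](C)CCC/C(CO[Si](c3ccccc3)(c3ccccc3)C(C)(C)C)=C\C(=O)[C@@H]12
F8 | step 21 | C8 alcohol with the configuration of the target (C8 epimer of 39) | C=C1C(=O)O[C@@H]2C[C@H](C)CCC/C(CO[Si](c3ccccc3)(c3ccccc3)C(C)(C)C)=C\[C@@H](O)[C@@H]12
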